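Retrosynthesis: the C7–C(CH3)2 bond is cut first (retro-Claisen to a 6-O-prenyl ether), then O1–C2 of the furan (back to an E stilbene), then the stilbene C=C (olefination). This leaves a ring A aldehyde and a ring B benzylphosphonate, and in ring B the C2'–prenyl and C5'–O bonds are cut last.
Forward: ring B is made from methyl 2-bromo-3-methoxybenzoate (C–H borylation/oxidation, MOM ether, Stille prenylation, ester to phosphonate) and ring A from 2,4,6-trihydroxybenzaldehyde (4-O-prenylation, bis-silylation). Olefination joins the two, the furan ring closes by O1–C2 bond formation, the prenyl group is moved from O6 to C7, and the protecting groups are removed.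
Enabling feature: in the benzofuran, O1 sits on C7a and the free hydroxyl on C4, and both carbons are ortho to C3a. In the open stilbene these are the 2- and 6-hydroxyls of a 2,6-dihydroxy-4-prenyloxyphenyl ring A and are interchangeable, so one closure distinguishes all three ring A oxygens (O1 in the furan, O4 free, O6 as prenyl ether).
Stereochemistry: the target has no stereocentre and no stereogenic double bond. The only stereo-element on the way, the E stilbene, comes from the olefination and disappears on cyclisation.

Key step: step 10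

Remark: the bicycle is numbered as a benzofuran (ring A is its benzo ring) and the 2-aryl group carries primes (ring B, C1' on C2); methyl 2-bromo-3-methoxybenzoate (1) is assumed to be commercial (otherwise one esterification from the commercial acid).

Step 1
Reactants: 1 methyl 2-bromo-3-methoxybenzoate
Product: 3 methyl 2-bromo-5-hydroxy-3-methoxybenzoate, via aryl boronate 2 (not isolated)
Conditions: B2pin2, [Ir(OMe)(cod)]2 (cat.), 4,4'-di-tert-butyl-2,2'-bipyridine (cat.), THF, 80 °C; evaporate; then KHSO5 (as 2KHSO5·KHSO4·K2SO4), acetone–H2O, rt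
Reagents that add atoms: bis(pinacolato)diboron, CC1(C)OB(OC1(C)C)B1OC(C)(C)C(C)(C)O1 (boron present only in 2); potassium peroxymonosulfate, [K+].[O-]S(=O)(=O)OO (supplies the phenol oxygen)
Why: Iridium-catalysed aromatic C–H borylation is sterically controlled and C5 is the only ring C–H of 1 without an ortho substituent, so boronate 2 should form there alone, and its oxidation by peroxymonosulfate (one-pot borylation/oxidation to a phenol) leaves the aryl bromide and the ester untouched.

Step 2
Reactants: 3 methyl 2-bromo-5-hydroxy-3-methoxybenzoate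
Product: 4 methyl 2-bromo-3-methoxy-5-(methoxymethoxy)benzoate
Conditions: MOMCl, i-Pr2NEt, CH2Cl2, 0 °C to rt
Reagents that add atoms: chloromethyl methyl ether, COCCl
Why: Williamson-type O-alkylation of the phenol gives the MOM acetal, which should withstand the cross-coupling, hydride, basic, oxidative and thermal steps that follow and is removed only at the end.

Step 3
Reactants: 4 methyl 2-bromo-3-methoxy-5-(methoxymethoxy)benzoate
Product: 5 methyl 3-methoxy-5-(methoxymethoxy)-2-(3-methylbut-2-en-1-yl)benzoate
Conditions: Bu3SnCH2CH=CMe2, Pd(PPh3)4 (cat.), DMF, 100 °C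
Reagents that add atoms: tributyl(3-methylbut-2-en-1-yl)stannane, CCCC[Sn](CCCC)(CCCC)CC=C(C)C
Why: Stille cross-coupling of the aryl bromide, which the ortho ester activates towards oxidative addition to zerovalent palladium, should place the linear prenyl group on C2 because reductive elimination occurs at the unsubstituted terminus of the allyl ligand, and the neutral conditions spare ester and acetal.

Step 4
Reactants: 5 methyl 3-methoxy-5-(methoxymethoxy)-2-(3-methylbut-2-en-1-yl)benzoate
Product: 6 [3-methoxy-5-(methoxymethoxy)-2-(3-methylbut-2-en-1-yl)phenyl]methanol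
Conditions: LiAlH4, THF, 0 °C
Reagents that add atoms: none
Why: Hydride reduction of the methyl ester gives the benzylic alcohol without touching the isolated trisubstituted alkene, the aryl ethers or the acetal.

Step 5
Reactants: 6 [3-methoxy-5-(methoxymethoxy)-2-(3-methylbut-2-en-1-yl)phenyl]methanol
Product: 7 1-(bromomethyl)-3-methoxy-5-(methoxymethoxy)-2-(3-methylbut-2-en-1-yl)benzene
Conditions: CBr4, PPh3, CH2Cl2, 0 °C
Reagents that add atoms: carbon tetrabromide, BrC(Br)(Br)Br
Why: In this Appel reaction bromide displaces the alkoxyphosphonium group by SN2 under neutral conditions that spare the MOM group, and the benzylic carbon, meta to both ring oxygens, has little tendency to ionise and attack the neighbouring prenyl alkene.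

Step 6
Reactants: 7 1-(bromomethyl)-3-methoxy-5-(methoxymethoxy)-2-(3-methylbut-2-en-1-yl)benzene
Product: 8 diethyl {[3-methoxy-5-(methoxymethoxy)-2-(3-methylbut-2-en-1-yl)phenyl]methyl}phosphonate
Conditions: P(OEt)3 (neat), 130 °C
Reagents that add atoms: triethyl phosphite, CCOP(OCC)OCC
Why: Michaelis–Arbuzov reaction of the primary benzylic bromide with triethyl phosphite should give the phosphonate with loss of bromoethane.

Step 7
Reactants: 9 2,4,6-trihydroxybenzaldehyde; 10 1-bromo-3-methylbut-2-ene (prenyl bromide)
Product: 11 2,6-dihydroxy-4-[(3-methylbut-2-en-1-yl)oxy]benzaldehyde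
Conditions: K2CO3 (1 equiv), acetone, rt
Reagents that add atoms: none
Why: Williamson etherification should select O4 because the para hydroxyl is the most acidic and the only one not hydrogen-bonded to the aldehyde, and one equivalent of weak base in acetone favours O- over C-alkylation.

Step 8
Reactants: 11 2,6-dihydroxy-4-[(3-methylbut-2-en-1-yl)oxy]benzaldehyde
Product: 12 2,6-bis[(tert-butyldimethylsilyl)oxy]-4-[(3-methylbut-2-en-1-yl)oxy]benzaldehyde
Conditions: TBSCl, imidazole, DMF, rt
Reagents that add atoms: tert-butyldimethylsilyl chloride, CC(C)(C)[Si](C)(C)Cl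
Why: Silyl ether formation at both ortho phenols removes the acidic protons that would quench the phosphonate anion and deactivate the aldehyde, and the groups can later be taken off by fluoride without acid, so the aryl prenyl ether and the MOM acetal are kept.

Step 9
Reactants: 8 diethyl {[3-methoxy-5-(methoxymethoxy)-2-(3-methylbut-2-en-1-yl)phenyl]methyl}phosphonate; 12 2,6-bis[(tert-butyldimethylsilyl)oxy]-4-[(3-methylbut-2-en-1-yl)oxy]benzaldehyde
Product: 14 2-{(E)-2-[3-methoxy-5-(methoxymethoxy)-2-(3-methylbut-2-en-1-yl)phenyl]ethenyl}-5-[(3-methylbut-2-en-1-yl)oxy]benzene-1,3-diol, via bis-silyl stilbene 13 (not isolated)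
Conditions: NaH, 15-crown-5 (cat.), THF, 0 °C to rt; then AcOH, Bu4NF, THF, 0 °C
Reagents that add atoms: none
Why: Horner–Wadsworth–Emmons olefination of the non-enolisable aldehyde with the benzylphosphonate anion should give the E stilbene 13 through the thermodynamically preferred anti adduct, and buffered fluoride then cleaves both aryl silyl ethers in the same flask, which also converges any partly desilylated material on the single diol 14.

Step 10
Reactants: 14 2-{(E)-2-[3-methoxy-5-(methoxymethoxy)-2-(3-methylbut-2-en-1-yl)phenyl]ethenyl}-5-[(3-methylbut-2-en-1-yl)oxy]benzene-1,3-diol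
Product: 15 2-[3-methoxy-5-(methoxymethoxy)-2-(3-methylbut-2-en-1-yl)phenyl]-6-[(3-methylbut-2-en-1-yl)oxy]-1-benzofuran-4-ol
Conditions: PhI(OAc)2 (1.05 equiv), MeCN, 0 °C to rt
Reagents that add atoms: none
Why: This is the oxidative cyclisation of an ortho-hydroxystilbene by a trivalent iodine reagent, a known way to 2-arylbenzofurans: PhI(OAc)2 binds the electron-rich alkene (or, after ligand exchange at a phenol, generates a quinone-methide-type cation) so that the carbon bearing ring B becomes electrophilic, an ortho phenol oxygen of ring A attacks it to form O1–C2, and loss of iodobenzene, acetic acid and the C2 proton gives the aromatic furan. The furan ring closes in a formally 5-endo-trig mode, which is feasible because the oxygen attacks a cation-like carbon and not a neutral alkene. No stereocentre is formed, and the E geometry of 14 is lost on aromatisation. No choice between the two hydroxyls is required, since the 2- and 6-hydroxyls of ring A in 14 are equivalent and either closure gives the same benzofuran, leaving the other oxygen as the free C4 hydroxyl and the prenyl ether on O6. Chemoselectivity over the two prenyl alkenes rests on the stilbene alkene being conjugated to the trioxygenated ring and being the only one with a phenol placed to trap it, and one equivalent of oxidant at 0 °C should limit further oxidation of the electron-rich ring.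

Step 11
Reactants: 15 2-[3-methoxy-5-(methoxymethoxy)-2-(3-methylbut-2-en-1-yl)phenyl]-6-[(3-methylbut-2-en-1-yl)oxy]-1-benzofuran-4-ol
Product: 16 {[2-[3-methoxy-5-(methoxymethoxy)-2-(3-methylbut-2-en-1-yl)phenyl]-6-[(3-methylbut-2-en-1-yl)oxy]-1-benzofuran-4-yl]oxy}tri(propan-2-yl)silane
Conditions: TIPSCl, imidazole, DMF, rt
Reagents that add atoms: triisopropylsilyl chloride, CC(C)[Si](Cl)(C(C)C)C(C)C
Why: Silyl ether formation at the only free phenol protects O4 for the thermal step and places a bulky group next to C5, the ortho position that would otherwise compete with C7 for the migrating allyl unit.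

Step 12
Reactants: 16 {[2-[3-methoxy-5-(methoxymethoxy)-2-(3-methylbut-2-en-1-yl)phenyl]-6-[(3-methylbut-2-en-1-yl)oxy]-1-benzofuran-4-yl]oxy}tri(propan-2-yl)silane
Product: 17 2-[3-methoxy-5-(methoxymethoxy)-2-(3-methylbut-2-en-1-yl)phenyl]-7-(2-methylbut-3-en-2-yl)-4-{[tri(propan-2-yl)silyl]oxy}-1-benzofuran-6-ol
Conditions: PhNEt2, 190 °C, sealed tube, argon
Reagents that add atoms: none
Why: In the aromatic Claisen rearrangement the concerted [3,3] shift of the aryl prenyl ether delivers the allyl unit with allylic transposition as the 2-methylbut-3-en-2-yl group, and C7 should be preferred over C5 because the C6–C7 bond of a benzofuran has the higher double-bond character and C5 is shielded by the silyl ether, after which enolisation restores the arene with O6 as a free phenol.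

Step 13
Reactants: 17 2-[3-methoxy-5-(methoxymethoxy)-2-(3-methylbut-2-en-1-yl)phenyl]-7-(2-methylbut-3-en-2-yl)-4-{[tri(propan-2-yl)silyl]oxy}-1-benzofuran-6-ol
Product: 18 2-[3-methoxy-5-(methoxymethoxy)-2-(3-methylbut-2-en-1-yl)phenyl]-7-(2-methylbut-3-en-2-yl)-1-benzofuran-4,6-diol
Conditions: Bu4NF, AcOH, THF, 0 °C
Reagents that add atoms: none
Why: Fluoride-induced cleavage of the aryl silyl ether, buffered with acetic acid so that the electron-rich diphenol is not kept as an oxidisable phenoxide, should leave the MOM acetal and both alkenes untouched.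

Step 14
Reactants: 18 2-[3-methoxy-5-(methoxymethoxy)-2-(3-methylbut-2-en-1-yl)phenyl]-7-(2-methylbut-3-en-2-yl)-1-benzofuran-4,6-diol
Product: 19 2-[5-hydroxy-3-methoxy-2-(3-methylbut-2-en-1-yl)phenyl]-7-(2-methylbut-3-en-2-yl)-1-benzofuran-4,6-diol (CNP0169501.0)
Conditions: HCl (aq., 3 M), MeOH, 40 °C
Reagents that add atoms: none
Why: Acid-catalysed acetal exchange with methanol removes the MOM group as dimethoxymethane, and in dilute acid at 40 °C neither the monosubstituted alkene of the 1,1-dimethylallyl group nor the ring B prenyl group, which has no ortho hydroxyl to cyclise onto, should be protonated at a competitive rate.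

Compound list
1 | methyl 2-bromo-3-methoxybenzoate | COC(=O)c1cccc(OC)c1Br | starting material
2 | methyl 2-bromo-3-methoxy-5-(4,4,5,5-tetramethyl-1,3,2-dioxaborolan-2-yl)benzoate | COC(=O)c1cc(B2OC(C)(C)C(C)(C)O2)cc(OC)c1Br | intermediate (not isolated)
3 | methyl 2-bromo-5-hydroxy-3-methoxybenzoate | COC(=O)c1cc(O)cc(OC)c1Br | intermediate
4 | methyl 2-bromo-3-methoxy-5-(methoxymethoxy)benzoate | COC(=O)c1cc(OCOC)cc(OC)c1Br | intermediate
5 | methyl 3-methoxy-5-(methoxymethoxy)-2-(3-methylbut-2-en-1-yl)benzoate | COC(=O)c1cc(OCOC)cc(OC)c1CC=C(C)C | intermediate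
6 | [3-methoxy-5-(methoxymethoxy)-2-(3-methylbut-2-en-1-yl)phenyl]methanol | OCc1cc(OCOC)cc(OC)c1CC=C(C)C | intermediate
7 | 1-(bromomethyl)-3-methoxy-5-(methoxymethoxy)-2-(3-methylbut-2-en-1-yl)benzene | BrCc1cc(OCOC)cc(OC)c1CC=C(C)C | intermediate
8 | diethyl {[3-methoxy-5-(methoxymethoxy)-2-(3-methylbut-2-en-1-yl)phenyl]methyl}phosphonate | CCOP(=O)(OCC)Cc1cc(OCOC)cc(OC)c1CC=C(C)C | intermediate
9 | 2,4,6-trihydroxybenzaldehyde | O=Cc1c(O)cc(O)cc1O | starting material
10 | 1-bromo-3-methylbut-2-ene (prenyl bromide) | CC(C)=CCBr | starting material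
11 | 2,6-dihydroxy-4-[(3-methylbut-2-en-1-yl)oxy]benzaldehyde | O=Cc1c(O)cc(OCC=C(C)C)cc1O | intermediate
12 | 2,6-bis[(tert-butyldimethylsilyl)oxy]-4-[(3-methylbut-2-en-1-yl)oxy]benzaldehyde | O=Cc1c(O[Si](C)(C)C(C)(C)C)cc(OCC=C(C)C)cc1O[Si](C)(C)C(C)(C)C | intermediate
13 | (E)-stilbene bis(tert-butyldimethylsilyl) ether: 2,6-bis(silyloxy)-4-prenyloxyphenyl joined by an E CH=CH to 3-methoxy-5-(methoxymethoxy)-2-prenylphenyl | CC(C)=CCOc1cc(O[Si](C)(C)C(C)(C)C)c(/C=C/c2cc(OCOC)cc(OC)c2CC=C(C)C)c(O[Si](C)(C)C(C)(C)C)c1 | intermediate (not isolated)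
14 | 2-{(E)-2-[3-methoxy-5-(methoxymethoxy)-2-(3-methylbut-2-en-1-yl)phenyl]ethenyl}-5-[(3-methylbut-2-en-1-yl)oxy]benzene-1,3-diol | Oc1cc(OCC=C(C)C)cc(O)c1/C=C/c1cc(OCOC)cc(OC)c1CC=C(C)C | intermediate
15 | 2-[3-methoxy-5-(methoxymethoxy)-2-(3-methylbut-2-en-1-yl)phenyl]-6-[(3-methylbut-2-en-1-yl)oxy]-1-benzofuran-4-ol | CC(C)=CCOc1cc(O)c2cc(-c3cc(OCOC)cc(OC)c3CC=C(C)C)oc2c1 | intermediate
16 | {[2-[3-methoxy-5-(methoxymethoxy)-2-(3-methylbut-2-en-1-yl)phenyl]-6-[(3-methylbut-2-en-1-yl)oxy]-1-benzofuran-4-yl]oxy}tri(propan-2-yl)silane | CC(C)=CCOc1cc(O[Si](C(C)C)(C(C)C)C(C)C)c2cc(-c3cc(OCOC)cc(OC)c3CC=C(C)C)oc2c1 | intermediate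
17 | 2-[3-methoxy-5-(methoxymethoxy)-2-(3-methylbut-2-en-1-yl)phenyl]-7-(2-methylbut-3-en-2-yl)-4-{[tri(propan-2-yl)silyl]oxy}-1-benzofuran-6-ol | C=CC(C)(C)c1c(O)cc(O[Si](C(C)C)(C(C)C)C(C)C)c2cc(-c3cc(OCOC)cc(OC)c3CC=C(C)C)oc12 | intermediate
18 | 2-[3-methoxy-5-(methoxymethoxy)-2-(3-methylbut-2-en-1-yl)phenyl]-7-(2-methylbut-3-en-2-yl)-1-benzofuran-4,6-diol | C=CC(C)(C)c1c(O)cc(O)c2cc(-c3cc(OCOC)cc(OC)c3CC=C(C)C)oc12 | intermediate
19 | 2-[5-hydroxy-3-methoxy-2-(3-methylbut-2-en-1-yl)phenyl]-7-(2-methylbut-3-en-2-yl)-1-benzofuran-4,6-diol (CNP0169501.0) | C=CC(C)(C)c1c(O)cc(O)c2cc(-c3cc(O)cc(OC)c3CC=C(C)C)oc12 | target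

Total step count: 14. Longest linear sequence: 12 steps (steps 1–6, then 9–14); the ring A branch (steps 7–8) joins at step 9.

Steps most likely to fail

1. Step 10 (oxidative cyclisation). What may go wrong: the oxidant attacks the phloroglucinol-type ring A itself (dearomatisation, oxidative coupling) or oxidises the benzofuranol as it forms, in competition with closure of the furan. Fallback: the dehydrogenation is split into a halocyclisation and an elimination, without hypervalent iodine. Setting out from 14, I2 and K2CO3 in THF at 0 °C should add across the stilbene alkene with capture by a ring A phenol to give the racemic trans-3-iodo-2-aryl-2,3-dihydro-1-benzofuran-4-ol F1. Continued stirring with the carbonate at room temperature should expel iodide from the benzylic C3, assisted by the electron-rich ring A, together with the C2 proton, and return to the route at 15.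

2. Step 12 (Claisen rearrangement). What may go wrong: at 190 °C the newly formed ortho-(1,1-dimethylallyl)phenol reacts further (abnormal Claisen isomerisation of the side chain, addition of the phenol to the vinyl group), or the prenyl ether fragments before it rearranges. Fallback: the phenol is captured as it forms. Setting out from 16, heating in acetic anhydride and N,N-diethylaniline with NaOAc at 180 °C should give the 6-acetate F2, in which the oxygen can no longer take part in follow-up reactions. Brief treatment with K2CO3 in MeOH at 0 °C should then remove the acetyl group while the triisopropylsilyl ether stays, returning to the route at 17.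

3. Step 9 (olefination). What may go wrong: slow addition to the doubly ortho-substituted aldehyde, and transfer of a silyl group from an ortho phenol oxygen to the β-alkoxide before phosphate is expelled, which stops the elimination. Fallback: a salt-free Wittig reaction, which forms the oxaphosphetane directly and has no long-lived alkoxide. Setting out from bromide 7, PPh3 in toluene at 90 °C should give the benzyltriphenylphosphonium bromide F3. Its ylide (NaN(SiMe3)2, THF, −78 °C to rt) with aldehyde 12 should give stilbene 13 together with its Z isomer F4. Catalytic PhSSPh under visible light in THF should equilibrate F4 to the E isomer, so the fallback returns to the route at 13, which is desilylated with buffered Bu4NF as in step 9.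

Further compounds
F1 | step 10 | trans-3-iodo-2-[3-methoxy-5-(methoxymethoxy)-2-(3-methylbut-2-en-1-yl)phenyl]-6-[(3-methylbut-2-en-1-yl)oxy]-2,3-dihydro-1-benzofuran-4-ol (racemic; one enantiomer drawn) | CC(C)=CCOc1cc(O)c2c(c1)O[C@@H](c1cc(OCOC)cc(OC)c1CC=C(C)C)[C@@H]2I
F2 | step 12 | 2-[3-methoxy-5-(methoxymethoxy)-2-(3-methylbut-2-en-1-yl)phenyl]-7-(2-methylbut-3-en-2-yl)-4-{[tri(propan-2-yl)silyl]oxy}-1-benzofuran-6-yl acetate | C=CC(C)(C)c1c(OC(C)=O)cc(O[Si](C(C)C)(C(C)C)C(C)C)c2cc(-c3cc(OCOC)cc(OC)c3CC=C(C)C)oc12
F3 | step 9 | {[3-methoxy-5-(methoxymethoxy)-2-(3-methylbut-2-en-1-yl)phenyl]methyl}triphenylphosphonium bromide | CC(C)=CCc1c(C[P+](c2ccccc2)(c2ccccc2)c2ccccc2)cc(OCOC)cc1OC.[Br-]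
F4 | step 9 | (Z) isomer of stilbene bis(tert-butyldimethylsilyl) ether 13 | CC(C)=CCOc1cc(O[Si](C)(C)C(C)(C)C)c(/C=C\c2cc(OCOC)cc(OC)c2CC=C(C)C)c(O[Si](C)(C)C(C)(C)C)c1
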